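Grey holds half of teal's free catalyst on the same substrate charge, and at twice the time it stands about where teal stands: 17.4% of the charge turned at 5.7 min, against 17.9% at 2.9 min.

| flask | substrate | free catalyst | time |
|---|---|---|---|
| teal | 0.120 M | 0.00120 M |  |
| blue | 0.0600 M | 0.00120 M |  |
| violet | 0.360 M | 0.00120 M |  |
| grey | 0.120 M | 6.00 × 10⁻⁴ M |  |
| amber | 0.120 M | 3.40 × 10⁻⁴ M | 20 min |

- teal run (time / min: [product] / M): 2.9: 0.0215; 5.7: 0.0353; 8.6: 0.0476; 11: 0.0574; 14: 0.0634; 17: 0.0684; 20: 0.0750
- blue run (time / min: [product] / M): 2.9: 0.0114; 5.7: 0.0196; 8.6: 0.0255; 11: 0.0281; 14: 0.0337; 17: 0.0379; 20: 0.0402
- violet run (time / min: [product] / M): 2.9: 0.0591; 5.7: 0.0951; 8.6: 0.1206; 11: 0.1366; 14: 0.1526; 17: 0.1641; 20: 0.1732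
- grey run (time / min: [product] / M): 2.9: 0.0124; 5.7: 0.0209; 8.6: 0.0287; 11: 0.0340; 14: 0.0416; 17: 0.0452; 20: 0.0504

(scatter of a reading: 0.001 M)

- Overall: substrate -> product, with free catalyst as catalyst.
- Constant volume, constant temperature.
- What is held in complexes is read along with the free species.
- An order is taken over about fifteen percent of the charge, up and down.

1. how the opening rate goes with [free catalyst] round the charge of the teal run: the exponent of the rate at two percent of substrate gone to product
2. how the opening rate goes with [substrate] round the charge of the teal run: the exponent of the rate at two percent of substrate gone to product (one fixed amount of product, the same in the runs compared)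
3. the blue run starts with 0.0600 M less of substrate than the teal run, and with no product. Compared where both hold the same amount of substrate, once fifteen percent of what the blue run was charged with has turned into product, is the blue run faster, slower or alike (within a tenth)?
4. product in the amber run at 20 min, as a share of the substrate charged

That comparison suggests one clock for flasks with the same substrate charge. The usual term is variable time normalisation. We count amber's time in 5.67 min of teal-minutes, a flask's time multiplied by its free catalyst charge and divided by teal's. On grey's charge the same span is 11.3 min, so we have two separate ways to amber's share, each from the nearest reading: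

teal at 5.7 min: 29.4% of the charge

grey at 11 min: 28.3% of the charge

They differ by 1.1 percentage points, and one reading carries a scatter of 0.833% of the charge, so the two roughly agree. But the difference has a direction. Pairing grey with teal at doubled times, teal leads by 0.5 points at 2.9 min, 1.1 points at 5.7 min and 2 points at 8.6 min. In these readings the clock therefore seems good at the opening and slips later, with grey, the flask holding less free catalyst, falling behind teal.

Amber holds less free catalyst than grey, so teal's figure is the one that flatters. As our own reckoning we take the mean of the two ways, 28.9%.

The forecast stands a little higher than our mean, at 29.3%, by “time scaling from grey”. It gives 1 for the order in free catalyst, 1 for the order in substrate, and faster for blue.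

The flask gives 28.7% for amber, orders of 1.0 in free catalyst and 1.0 in substrate, and faster for blue.

    free catalyst + substrate → product + free catalyst (59.40 M⁻¹ min⁻¹)
    free catalyst + product ⇌ catalyst-product complex, settled at all times (4.890 M⁻¹)
    free catalyst + product → spent catalyst + product (0.7620 M⁻¹ min⁻¹)

Grey's opening rate over teal's, at one amount of product, is 0.50, the ratio of their catalyst charges. At 5.67 min on the clock, amber's 28.7% lies 0.70 points from teal's reading at 5.7 min, a gap smaller than the scatter of that one reading. Grey shows the slip further on: its half of the charge, reached at 28.8 min, comes to 14.4 min of teal-minutes, while teal's reading at 14 min already stands at 52.8%.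

The readings were generated by integration on assumed constants.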